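**Retrosynthetic overview**
1. Target 12 is an isoflavone; its pyranone ring (ring C) is closed last, by acid cyclization and loss of methanol from the β-keto acetal 10, which comes from hydrogenolysis of the bis-benzyl ether 9.
2. Acetal 9 comes from chalcone 8 by an oxidative 1,2-shift of ring B (Tl(NO3)3 in methanol), which moves the aryl group from Cβ to Cα.
3. Chalcone 8 comes from a Claisen–Schmidt aldol condensation of acetophenone 5 with 2,4,5-trimethoxybenzaldehyde 6; this C–C bond becomes C2–C3 of the target.
4. Acetophenone 5 comes from benzylation of 4, which comes from regioselective C-acetylation of methoxyhydroquinone 3, made by Dakin oxidation of vanillin 1.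
5. Ring order: rings A and B are bought as arenes; ring C is the only ring built, in the last step.

Assumption: the target SMILES has no stereocentre and no stereogenic double bond (an achiral isoflavone), so the single-enantiomer requirement is met trivially; chiral intermediates are racemic and their stereocentres are removed before the end.

**Route**

Step 1
Reactants: 1 vanillin (4-hydroxy-3-methoxybenzaldehyde)
Product: 3 2-methoxybenzene-1,4-diol (methoxyhydroquinone), via aryl formate 2 (not isolated)
Conditions: 30% H2O2 (1.1 equiv), NaOH (1.05 equiv), H2O, N2, 0 °C to rt (below 40 °C); then 2 M HCl to pH 3, EtOAc extraction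
Reagents that add atoms: hydrogen peroxide, OO
Why: Dakin oxidation, in which hydroperoxide adds to the aldehyde of the p-hydroxybenzaldehyde, the electron-rich aryl group migrates to oxygen and the formate 2 is saponified in the same pot; no stereocentre is involved.

Step 2
Reactants: 3 2-methoxybenzene-1,4-diol
Product: 4 1-(2,5-dihydroxy-4-methoxyphenyl)ethan-1-one
Conditions: AcOH (1.5 equiv), BF3·OEt2 (4 equiv), N2, 90 °C, 2 h; then ice–water, filter or extract
Reagents that add atoms: acetic acid, CC(=O)O
Why: BF3-mediated Friedel–Crafts (Nencki-type) C-acylation goes to the only unhindered position activated by two donors (para to OMe, ortho to OH), giving the chelated o-hydroxyacetophenone; no stereocentre.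

Step 3
Reactants: 4 1-(2,5-dihydroxy-4-methoxyphenyl)ethan-1-one
Product: 5 1-[2,5-bis(benzyloxy)-4-methoxyphenyl]ethan-1-one
Conditions: BnBr (2.5 equiv), K2CO3 (3 equiv), KI (cat.), DMF, N2, 70 °C, 6 h
Reagents that add atoms: benzyl bromide, BrCc1ccccc1
Why: Williamson ether synthesis (SN2), where hot DMF and excess reagent also alkylate the hydrogen-bonded 2-OH, so that no free phenol is left to be oxidized in step 5; no stereocentre.

Step 4
Reactants: 5 1-[2,5-bis(benzyloxy)-4-methoxyphenyl]ethan-1-one; 6 2,4,5-trimethoxybenzaldehyde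
Product: 8 (E)-1-[2,5-bis(benzyloxy)-4-methoxyphenyl]-3-(2,4,5-trimethoxyphenyl)prop-2-en-1-one, via aldol adduct 7 (not isolated)
Conditions: KOH (50% aq, 4 equiv), EtOH, rt, 24–48 h; dilute HCl, crystallize from EtOH
Reagents that add atoms: none
Why: Claisen–Schmidt crossed aldol condensation, in which the enolate of the only enolizable partner adds to the non-enolizable aldehyde and E1cB dehydration of racemic 7 gives the thermodynamically favoured E-enone, so the carbinol stereocentre is destroyed.

Step 5
Reactants: 8 (E)-1-[2,5-bis(benzyloxy)-4-methoxyphenyl]-3-(2,4,5-trimethoxyphenyl)prop-2-en-1-one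
Product: 9 1-[2,5-bis(benzyloxy)-4-methoxyphenyl]-3,3-dimethoxy-2-(2,4,5-trimethoxyphenyl)propan-1-one (racemic)
Conditions: Tl(NO3)3·3H2O (1.1 equiv), MeOH–HC(OMe)3–CH2Cl2 (2:2:1), rt, 3–16 h; filter off the thallium salt, aq. NaHCO3
Reagents that add atoms: methanol, CO
Why: Oxidative 1,2-aryl rearrangement of a chalcone, where methoxythallation of the enone by trivalent thallium and reductive loss of monovalent thallium drive migration of the very electron-rich 2,4,5-trimethoxyphenyl group from Cβ to Cα and methanol traps the oxocarbenium ion as the dimethyl acetal; the new C2 stereocentre is racemic and is lost in step 6.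

Step 6
Reactants: 9 1-[2,5-bis(benzyloxy)-4-methoxyphenyl]-3,3-dimethoxy-2-(2,4,5-trimethoxyphenyl)propan-1-one
Product: 12 6-hydroxy-7-methoxy-3-(2,4,5-trimethoxyphenyl)-4H-chromen-4-one (target), via debenzylated acetal 10 (not isolated), via 2-methoxyisoflavanone 11 (not isolated)
Conditions: H2 (1 atm), 10% Pd/C, EtOAc–MeOH (1:1), rt, to uptake of 2 equiv H2; filter through Celite under N2; then conc. HCl (cat.), MeOH, reflux, 1–2 h
Reagents that add atoms: none
Why: Hydrogenolysis of both aryl benzyl ethers, then acid-catalysed addition of the 2-OH to the acetal-derived oxocarbenium ion (giving 11) and β-elimination of methanol, gives the aromatic chromen-4-one; debenzylating before the C2=C3 bond exists avoids its over-reduction, and all stereocentres vanish.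

**Compound list**
1 | vanillin (4-hydroxy-3-methoxybenzaldehyde) | COc1cc(C=O)ccc1O | starting material
2 | 4-hydroxy-3-methoxyphenyl formate | COc1cc(OC=O)ccc1O | intermediate
3 | 2-methoxybenzene-1,4-diol (methoxyhydroquinone) | COc1cc(O)ccc1O | intermediate
4 | 1-(2,5-dihydroxy-4-methoxyphenyl)ethan-1-one | CC(=O)c1cc(O)c(OC)cc1O | intermediate
5 | 1-[2,5-bis(benzyloxy)-4-methoxyphenyl]ethan-1-one | CC(=O)c1cc(OCc2ccccc2)c(OC)cc1OCc1ccccc1 | intermediate
6 | 2,4,5-trimethoxybenzaldehyde | COc1cc(OC)c(OC)cc1C=O | starting material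
7 | 1-[2,5-bis(benzyloxy)-4-methoxyphenyl]-3-hydroxy-3-(2,4,5-trimethoxyphenyl)propan-1-one (racemic) | COc1cc(OCc2ccccc2)c(cc1OCc1ccccc1)C(=O)CC(O)c1cc(OC)c(OC)cc1OC | intermediate
8 | (E)-1-[2,5-bis(benzyloxy)-4-methoxyphenyl]-3-(2,4,5-trimethoxyphenyl)prop-2-en-1-one | COc1cc(OCc2ccccc2)c(cc1OCc1ccccc1)C(=O)/C=C/c1cc(OC)c(OC)cc1OC | intermediate
9 | 1-[2,5-bis(benzyloxy)-4-methoxyphenyl]-3,3-dimethoxy-2-(2,4,5-trimethoxyphenyl)propan-1-one (racemic) | COc1cc(OCc2ccccc2)c(cc1OCc1ccccc1)C(=O)C(C(OC)OC)c1cc(OC)c(OC)cc1OC | intermediate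
10 | 1-(2,5-dihydroxy-4-methoxyphenyl)-3,3-dimethoxy-2-(2,4,5-trimethoxyphenyl)propan-1-one (racemic) | COc1cc(O)c(cc1O)C(=O)C(C(OC)OC)c1cc(OC)c(OC)cc1OC | intermediate
11 | 6-hydroxy-2,7-dimethoxy-3-(2,4,5-trimethoxyphenyl)chroman-4-one (racemic diastereomer mixture) | COC1Oc2cc(OC)c(O)cc2C(=O)C1c1cc(OC)c(OC)cc1OC | intermediate
12 | 6-hydroxy-7-methoxy-3-(2,4,5-trimethoxyphenyl)-4H-chromen-4-one | COc1cc2occ(-c3cc(OC)c(OC)cc3OC)c(=O)c2cc1O | target

**Summary**
Total step count: 6. Longest linear sequence: 6 steps (1 → 3 → 4 → 5 → 8 → 9 → 12); aldehyde 6 is bought and enters at step 4.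

Steps most likely to fail, with fallbacks:

Step 5 (oxidative aryl shift on a substrate with two very electron-rich rings; ring oxidation or nitration may compete). The fallback sets out from 8 and comes back at 12, replacing steps 5 and 6 by the epoxide–acyl-shift approach. Weitz–Scheffer epoxidation of 8 (30% H2O2, NaOH, MeOH–acetone, 0 °C to rt) gives racemic trans-[2,5-bis(benzyloxy)-4-methoxyphenyl][3-(2,4,5-trimethoxyphenyl)oxiran-2-yl]methanone F2. BF3·OEt2 (0.5 equiv) in dry toluene–Et2O at 0 °C opens the epoxide at the benzylic carbon with a 1,2-acyl shift, giving 3-[2,5-bis(benzyloxy)-4-methoxyphenyl]-3-oxo-2-(2,4,5-trimethoxyphenyl)propanal F3. Hydrogenolysis (H2, 10% Pd/C, EtOAc) gives 3-(2,5-dihydroxy-4-methoxyphenyl)-3-oxo-2-(2,4,5-trimethoxyphenyl)propanal F4, which cyclodehydrates to 12 on brief warming in methanolic HCl.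

Step 6 (possible slow or unselective hydrogenolysis, reduction of the aryl ketone, or air oxidation of the hydroquinone 10). The fallback sets out from 9 and comes back at 12. It replaces reductive cleavage by Lewis-acid dealkylation with a cation scavenger: BCl3 (4 equiv) and pentamethylbenzene (6 equiv) in CH2Cl2 at −78 °C cleave both benzyl ethers, the one ortho to the ketone by chelation, and ionize the acetal. A methanol quench and short reflux with the HCl formed carry the material through 10 and 11 to 12 without hydrogen or palladium. No new compound arises (F0).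

Step 2 (acylation of an air-sensitive free hydroquinone; regiochemistry rests on electronic bias). The fallback sets out from 3 and comes back at 5, protecting before acylating. Bis-benzylation of 3 (BnBr, K2CO3, DMF, 60 °C, N2) gives the air-stable 1,4-bis(benzyloxy)-2-methoxybenzene F1. F1 is acetylated para to the methoxy group under mild mixed-anhydride Friedel–Crafts conditions (AcOH, (CF3CO)2O, cat. H3PO4, 0 °C to rt) that do not cleave benzyl ethers, giving 5 directly and replacing steps 2 and 3.

**Further compounds**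
F1 | step 2 | 1,4-bis(benzyloxy)-2-methoxybenzene | COc1cc(OCc2ccccc2)ccc1OCc1ccccc1
F2 | step 5 | trans-[2,5-bis(benzyloxy)-4-methoxyphenyl][3-(2,4,5-trimethoxyphenyl)oxiran-2-yl]methanone (racemic, one enantiomer drawn) | COc1cc(OCc2ccccc2)c(cc1OCc1ccccc1)C(=O)[C@H]1O[C@@H]1c1cc(OC)c(OC)cc1OC
F3 | step 5 | 3-[2,5-bis(benzyloxy)-4-methoxyphenyl]-3-oxo-2-(2,4,5-trimethoxyphenyl)propanal (racemic) | COc1cc(OCc2ccccc2)c(cc1OCc1ccccc1)C(=O)C(C=O)c1cc(OC)c(OC)cc1OC
F4 | step 5 | 3-(2,5-dihydroxy-4-methoxyphenyl)-3-oxo-2-(2,4,5-trimethoxyphenyl)propanal (racemic) | COc1cc(O)c(cc1O)C(=O)C(C=O)c1cc(OC)c(OC)cc1OC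
F0 | step 6 | none | none
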